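**Plan**

- Retrosynthesis: the CH2OH group on C3 is taken back to a carboxylic acid. That acid and the benzylic carbon on C4 are then re-joined through a benzylic C–O bond into a cis-fused γ-aryl lactone. The bicyclic lactone is finally cut at C2–C3 and at C4–C5 of the oxolane.
- Enabling feature: the ArCH(2)–O(1)–CH2(5) ether of the oxolane ring is a masked carbonyl ylide. C3 and C4 carry their CH2OH carbon and benzylic carbon cis, so both fit into the ring of a 3-alkoxy-5-aryl-2(5H)-furanone whose ring alkene is C3=C4.
- Forward order: the furanone ring is made first (asymmetric allylation and lactonisation, ozonolysis, O-benzylation). The oxolane ring is then formed by [3+2] cycloaddition. The lactone ring is opened by hydrogenolysis and the acid is reduced.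
- Stereochemistry: one catalyst-set carbinol centre (S, C5 of the furanone) sends the ylide to the opposite ring face and so fixes C3 and C4. Exo approach sets C2. The directing centre is then erased as the benzyl CH2.

Key step: step 5

Assumption: in step 1 the ligand antipode that delivers the S carbinol is used; the sense of induction with aldehyde 1 is to be confirmed on the first run.

**Route**

Step 1
Reactants: 1 4-(benzyloxy)-3-methoxybenzaldehyde; 2 ethyl 2-(bromomethyl)acrylate
Product: 5 (S)-5-[4-(benzyloxy)-3-methoxyphenyl]-3-methylenedihydrofuran-2(3H)-one, via silyl ether 3 (not isolated), via hydroxy ester 4 (not isolated)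
Conditions: CrCl2 (10 mol %), chiral 1,8-bis(4-isopropyl-4,5-dihydrooxazol-2-yl)-3,6-di-tert-butylcarbazole ligand (12 mol %), Mn powder, Me3SiCl, iPr2NEt, THF, rt; then 1 M HCl, THF; then TsOH·H2O (cat.), CH2Cl2, rt
Reagents that add atoms: none
Why: Catalytic asymmetric Nozaki–Hiyama–Kishi-type 2-(alkoxycarbonyl)allylation, in which the allylchromium species from 2 adds to the aldehyde through a closed six-membered transition state inside the chiral ligand pocket and so sets the S carbinol centre, Me3SiCl releases trivalent chromium from the alkoxide, Mn returns it to divalent chromium, and acid frees the alcohol, which closes to the γ-lactone.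

Step 2
Reactants: 5 (S)-5-[4-(benzyloxy)-3-methoxyphenyl]-3-methylenedihydrofuran-2(3H)-one
Product: 7 (S)-5-[4-(benzyloxy)-3-methoxyphenyl]-3-hydroxyfuran-2(5H)-one, via ozonide 6 (not isolated)
Conditions: O3, CH2Cl2, −78 °C, feed stopped at the end point; then Me2S, −78 °C to rt
Reagents that add atoms: ozone, [O-][O+]=O
Why: Ozonolysis of the exocyclic 1,1-disubstituted alkene with reductive work-up should give the α-keto lactone, which rests as its conjugated enol 7; the alkene is expected to react faster than the dialkoxy arene at −78 °C, and the C5 centre is not involved.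

Step 3
Reactants: 7 (S)-5-[4-(benzyloxy)-3-methoxyphenyl]-3-hydroxyfuran-2(5H)-one
Product: 8 (S)-3-(benzyloxy)-5-[4-(benzyloxy)-3-methoxyphenyl]furan-2(5H)-one
Conditions: BnOH, PPh3, DIAD, THF, 0 °C to rt
Reagents that add atoms: benzyl alcohol, OCc1ccccc1
Why: Mitsunobu O-alkylation of the acidic enol hydroxyl under essentially neutral conditions, chosen so that the base-sensitive C5 centre (benzylic and γ to the carbonyl) is not epimerised.

Step 4
Reactants: 1 4-(benzyloxy)-3-methoxybenzaldehyde; 9 (trimethylsilyl)methanol (2.5 equiv)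
Product: 10 4-(benzyloxy)-3-methoxybenzaldehyde bis[(trimethylsilyl)methyl] acetal
Conditions: TsOH·H2O (cat.), cyclohexane, reflux, Dean–Stark trap; Et3N quench
Reagents that add atoms: none
Why: Acid-catalysed acetalisation driven by azeotropic removal of water; it places on the aldehyde carbon one leaving group and the CH2SiMe3 group needed for the later 1,3-elimination.

Step 5
Reactants: 10 4-(benzyloxy)-3-methoxybenzaldehyde bis[(trimethylsilyl)methyl] acetal (2.5 equiv); 8 (S)-3-(benzyloxy)-5-[4-(benzyloxy)-3-methoxyphenyl]furan-2(5H)-one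
Product: 13 (3S,3aR,6R,6aR)-6a-(benzyloxy)-3,6-bis[4-(benzyloxy)-3-methoxyphenyl]tetrahydro-1H,3H-furo[3,4-c]furan-1-one, via chloro ether 11 (not isolated), via carbonyl ylide 12 (not isolated)
Conditions: AcCl (1 equiv per 10), SOCl2 (cat.), CH2Cl2, 0 °C to rt, volatiles removed in vacuo; crude 11 in MeCN added slowly to 8 and dried CsF, MeCN, rt
Reagents that add atoms: none
Why: Acetyl chloride turns acetal 10 into α-chloro ether 11, which ionises readily to an oxocarbenium ion stabilised by the para-benzyloxy aryl group; fluoride then removes the silyl group (silicon-based 1,3-elimination) and the carbonyl ylide 12, a four-electron C–O–C dipole, adds across the C3=C4 bond of 8 in a concerted, asynchronous [3+2] cycloaddition. The closest known reaction type is the fluoride-induced generation of nonstabilised carbonyl ylides from α-chloroalkyl silylmethyl ethers and their cycloaddition to acrylates, enones and related activated alkenes. The oxolane ring is closed by intermolecular suprafacial [π4s+π2s] cycloaddition, both C–C bonds forming on the same face of the ring alkene, so the new ring is necessarily cis-fused to the lactone ring. C3a and C6a follow from addition to the face of 8 opposite to its C5 aryl group (substrate control by the temporary stereocentre), and C6 from exo approach of the ylide with its aryl group in the outside (E) position, which places that aryl over the benzyloxy oxygen and on the convex face instead of over the lactone ring. The step needs regioselectivity, secured because the unsubstituted CH2 terminus of the ylide carries the larger HOMO coefficient and bonds to the β-carbon C4 of the unsaturated lactone while the aryl-stabilised terminus bonds to C3; it needs face selectivity, secured by the C5 aryl group; and the cis relation of the future CH2OH and benzyl carbons is secured by the ring of 8, which holds them on the same side of the alkene.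

Step 6
Reactants: 13 (3S,3aR,6R,6aR)-6a-(benzyloxy)-3,6-bis[4-(benzyloxy)-3-methoxyphenyl]tetrahydro-1H,3H-furo[3,4-c]furan-1-one
Product: 14 (2R,3R,4S)-3-hydroxy-2-(4-hydroxy-3-methoxyphenyl)-4-(4-hydroxy-3-methoxybenzyl)tetrahydrofuran-3-carboxylic acid
Conditions: H2 (1 atm), Pd/C (10 wt %), EtOAc/MeOH, rt, stopped after uptake of four equivalents
Reagents that add atoms: none
Why: Catalytic hydrogenolysis should cleave the three benzyl ethers and the benzylic acyloxy C–O bond of the γ-aryl lactone (a cyclic benzyl ester), which is a better leaving group and less hindered than the benzylic alkyl ether C–O flanked by the quaternary carbon; the temporary stereocentre becomes the benzyl CH2 and no stereocentre of 14 is touched.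

Step 7
Reactants: 14 (2R,3R,4S)-3-hydroxy-2-(4-hydroxy-3-methoxyphenyl)-4-(4-hydroxy-3-methoxybenzyl)tetrahydrofuran-3-carboxylic acid
Product: 15 (2R,3S,4S)-2-(4-hydroxy-3-methoxyphenyl)-4-(4-hydroxy-3-methoxybenzyl)-3-(hydroxymethyl)tetrahydrofuran-3-ol
Conditions: BH3·THF (excess), THF, 0 °C to rt; MeOH quench and repeated co-evaporation with MeOH
Reagents that add atoms: none
Why: Borane reduction of the carboxylic acid through its acyloxyborane is chemoselective in the presence of phenols and the tertiary alcohol (carried as borates and released by methanolysis) and leaves the benzylic ether and all three stereocentres untouched.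

**Compound list**

1 | 4-(benzyloxy)-3-methoxybenzaldehyde | O=Cc1ccc(OCc2ccccc2)c(OC)c1 | starting material
2 | ethyl 2-(bromomethyl)acrylate | C=C(CBr)C(=O)OCC | starting material
3 | ethyl (S)-4-[4-(benzyloxy)-3-methoxyphenyl]-2-methylene-4-[(trimethylsilyl)oxy]butanoate | CCOC(=O)C(=C)C[C@H](O[Si](C)(C)C)c1ccc(OCc2ccccc2)c(OC)c1 | intermediate
4 | ethyl (S)-4-[4-(benzyloxy)-3-methoxyphenyl]-4-hydroxy-2-methylenebutanoate | CCOC(=O)C(=C)C[C@H](O)c1ccc(OCc2ccccc2)c(OC)c1 | intermediate
5 | (S)-5-[4-(benzyloxy)-3-methoxyphenyl]-3-methylenedihydrofuran-2(3H)-one | C=C1C[C@@H](c2ccc(OCc3ccccc3)c(OC)c2)OC1=O | intermediate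
6 | (8S)-8-[4-(benzyloxy)-3-methoxyphenyl]-1,2,4,7-tetraoxaspiro[4.4]nonan-6-one (secondary ozonide of 5, spiro centre unassigned) | O=C1O[C@H](c2ccc(OCc3ccccc3)c(OC)c2)CC12OOCO2 | intermediate
7 | (S)-5-[4-(benzyloxy)-3-methoxyphenyl]-3-hydroxyfuran-2(5H)-one | O=C1O[C@H](c2ccc(OCc3ccccc3)c(OC)c2)C=C1O | intermediate
8 | (S)-3-(benzyloxy)-5-[4-(benzyloxy)-3-methoxyphenyl]furan-2(5H)-one | O=C1O[C@H](c2ccc(OCc3ccccc3)c(OC)c2)C=C1OCc1ccccc1 | intermediate
9 | (trimethylsilyl)methanol | C[Si](C)(C)CO | starting material
10 | 4-(benzyloxy)-3-methoxybenzaldehyde bis[(trimethylsilyl)methyl] acetal | C[Si](C)(C)COC(OC[Si](C)(C)C)c1ccc(OCc2ccccc2)c(OC)c1 | intermediate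
11 | ({chloro[4-(benzyloxy)-3-methoxyphenyl]methoxy}methyl)trimethylsilane (racemic α-chloro ether) | C[Si](C)(C)COC(Cl)c1ccc(OCc2ccccc2)c(OC)c1 | intermediate
12 | carbonyl ylide from 1 and a methylene unit, ArCH=O(+)–CH2(−) with Ar = 4-(benzyloxy)-3-methoxyphenyl | [CH2-][O+]=Cc1ccc(OCc2ccccc2)c(OC)c1 | intermediate
13 | (3S,3aR,6R,6aR)-6a-(benzyloxy)-3,6-bis[4-(benzyloxy)-3-methoxyphenyl]tetrahydro-1H,3H-furo[3,4-c]furan-1-one | O=C1O[C@H](c2ccc(OCc3ccccc3)c(OC)c2)[C@H]2CO[C@H](c3ccc(OCc4ccccc4)c(OC)c3)[C@@]12OCc1ccccc1 | intermediate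
14 | (2R,3R,4S)-3-hydroxy-2-(4-hydroxy-3-methoxyphenyl)-4-(4-hydroxy-3-methoxybenzyl)tetrahydrofuran-3-carboxylic acid | COc1cc(C[C@H]2CO[C@H](c3ccc(O)c(OC)c3)[C@@]2(O)C(=O)O)ccc1O | intermediate
15 | (2R,3S,4S)-2-(4-hydroxy-3-methoxyphenyl)-4-(4-hydroxy-3-methoxybenzyl)-3-(hydroxymethyl)tetrahydrofuran-3-ol | COc1cc(C[C@H]2CO[C@H](c3ccc(O)c(OC)c3)[C@@]2(O)CO)ccc1O | target

**Count and risks**

Total step count: 7. Longest linear sequence: 6 steps (steps 1, 2, 3, 5, 6 and 7 from aldehyde 1); step 4 is the one-step side branch.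

Steps most likely to fail:

Step 5. The short-lived ylide may close to the oxirane or dimerise faster than it adds to the trisubstituted, alkoxy-bearing alkene. The approach may be endo instead of exo, giving the wrong configuration at the aryl-bearing carbon. Fluoride or the ylide may deprotonate C5 of 8 and erode its configuration. The fallback sets out from 8 (and uses 10) and comes back at 13; it forms the same two bonds one after the other. Benzophenone-sensitised photoaddition of methanol to 8 (MeOH, Ph2CO, 350 nm) should add a hydroxymethyl radical to C4 anti to the C5 aryl group. This gives (4R,5S)-3-(benzyloxy)-5-[4-(benzyloxy)-3-methoxyphenyl]-4-(hydroxymethyl)dihydrofuran-2(3H)-one F1 as a C3 epimer mixture. Transacetalisation of F1 with excess 10 (pyridinium p-toluenesulfonate, toluene, removal of the silyl alcohol) gives the mixed acetal (4R,5S)-3-(benzyloxy)-5-[4-(benzyloxy)-3-methoxyphenyl]-4-({[4-(benzyloxy)-3-methoxyphenyl][(trimethylsilyl)methoxy]methoxy}methyl)dihydrofuran-2(3H)-one F2. LiN(SiMe3)2 and Me3SiCl (THF, −78 °C) convert it into the silyl ketene acetal (4R,5S)-3-(benzyloxy)-2-[(trimethylsilyl)oxy]-4,5-dihydrofuran bearing the same C4 acetal arm and C5 aryl group F3. Me3SiOTf (CH2Cl2, −78 °C) then ionises the acetal, and the tethered oxocarbenium ion is captured by the ketene acetal carbon (intramolecular Mukaiyama-type addition to an acetal). The tether forces cis fusion and the aryl group takes the convex face, giving 13.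

Step 6. Chemoselectivity between the two benzylic C–O bonds may be lost, with further hydrogenolysis of the oxolane C–O bond, or the reaction may stall before the hindered tertiary benzyl ether is cleaved. The fallback sets out from 13 and comes back at 14. Hydrogenolysis over Pd/C (EtOAc, 1 atm) is stopped as soon as the three benzyl ethers are gone, giving (3S,3aR,6R,6aR)-6a-hydroxy-3,6-bis(4-hydroxy-3-methoxyphenyl)tetrahydro-1H,3H-furo[3,4-c]furan-1-one F4. The lactone is then opened without a metal catalyst: NaBH4 and iPr2NEt in THF/iPrOH at 0 °C. The phenoxide para to the lactone benzylic carbon expels the carboxylate by 1,6-elimination, and the resulting para-quinone methide is reduced by hydride. The oxolane C–O bond would have to lose an alkoxide and should not react. Acidification gives 14.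

Step 1. The catalytic chromium allylation may give insufficient enantioselectivity or slow turnover with the electron-rich aldehyde. The fallback sets out from 1 and comes back at 5; it sets the carbinol centre by ketone reduction instead.
- Stetter reaction of 1 with ethyl acrylate (3-benzyl-5-(2-hydroxyethyl)-4-methylthiazolium chloride, Et3N, EtOH, 70 °C) gives ethyl 4-[4-(benzyloxy)-3-methoxyphenyl]-4-oxobutanoate F5.
- Asymmetric transfer hydrogenation with RuCl(p-cymene)[(S,S)-TsDPEN] in HCO2H/Et3N gives ethyl (S)-4-[4-(benzyloxy)-3-methoxyphenyl]-4-hydroxybutanoate F6.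
- TsOH-catalysed lactonisation gives (S)-5-[4-(benzyloxy)-3-methoxyphenyl]dihydrofuran-2(3H)-one F7.
- The lithium enolate (LiN(iPr)2, THF, −78 °C) is treated with dimethyl(methylene)ammonium iodide to give (5S)-5-[4-(benzyloxy)-3-methoxyphenyl]-3-[(dimethylamino)methyl]dihydrofuran-2(3H)-one F8.
- MeI gives {(5S)-5-[4-(benzyloxy)-3-methoxyphenyl]-2-oxotetrahydrofuran-3-yl}-N,N,N-trimethylmethanaminium iodide F9, and NaHCO3 eliminates trimethylamine to give 5.

Further compounds

F1 | step 5 | (4R,5S)-3-(benzyloxy)-5-[4-(benzyloxy)-3-methoxyphenyl]-4-(hydroxymethyl)dihydrofuran-2(3H)-one (C3 epimers) | O=C1O[C@H](c2ccc(OCc3ccccc3)c(OC)c2)[C@@H](CO)C1OCc1ccccc1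
F2 | step 5 | (4R,5S)-3-(benzyloxy)-5-[4-(benzyloxy)-3-methoxyphenyl]-4-({[4-(benzyloxy)-3-methoxyphenyl][(trimethylsilyl)methoxy]methoxy}methyl)dihydrofuran-2(3H)-one (acetal carbon and C3 unassigned) | O=C1O[C@H](c2ccc(OCc3ccccc3)c(OC)c2)[C@@H](COC(OC[Si](C)(C)C)c2ccc(OCc3ccccc3)c(OC)c2)C1OCc1ccccc1
F3 | step 5 | {[(4R,5S)-3-(benzyloxy)-5-[4-(benzyloxy)-3-methoxyphenyl]-4-({[4-(benzyloxy)-3-methoxyphenyl][(trimethylsilyl)methoxy]methoxy}methyl)-4,5-dihydrofuran-2-yl]oxy}trimethylsilane | C[Si](C)(C)OC1=C(OCc2ccccc2)[C@H](COC(OC[Si](C)(C)C)c2ccc(OCc3ccccc3)c(OC)c2)[C@@H](c2ccc(OCc3ccccc3)c(OC)c2)O1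
F4 | step 6 | (3S,3aR,6R,6aR)-6a-hydroxy-3,6-bis(4-hydroxy-3-methoxyphenyl)tetrahydro-1H,3H-furo[3,4-c]furan-1-one | O=C1O[C@H](c2ccc(O)c(OC)c2)[C@H]2CO[C@H](c3ccc(O)c(OC)c3)[C@@]12O
F5 | step 1 | ethyl 4-[4-(benzyloxy)-3-methoxyphenyl]-4-oxobutanoate | CCOC(=O)CCC(=O)c1ccc(OCc2ccccc2)c(OC)c1
F6 | step 1 | ethyl (S)-4-[4-(benzyloxy)-3-methoxyphenyl]-4-hydroxybutanoate | CCOC(=O)CC[C@H](O)c1ccc(OCc2ccccc2)c(OC)c1
F7 | step 1 | (S)-5-[4-(benzyloxy)-3-methoxyphenyl]dihydrofuran-2(3H)-one | O=C1CC[C@@H](c2ccc(OCc3ccccc3)c(OC)c2)O1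
F8 | step 1 | (5S)-5-[4-(benzyloxy)-3-methoxyphenyl]-3-[(dimethylamino)methyl]dihydrofuran-2(3H)-one (C3 epimers) | CN(C)CC1C[C@@H](c2ccc(OCc3ccccc3)c(OC)c2)OC1=O
F9 | step 1 | {(5S)-5-[4-(benzyloxy)-3-methoxyphenyl]-2-oxotetrahydrofuran-3-yl}-N,N,N-trimethylmethanaminium iodide (C3 epimers) | C[N+](C)(C)CC1C[C@@H](c2ccc(OCc3ccccc3)c(OC)c2)OC1=O.[I-]
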